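**Plan**

- Retrosynthesis: the two phenolic silyl ethers go last. The C2–C3 bond of the chroman-4-one ring is then cut: C2 is an ether carbon on O1 and C3 is the α-carbon of the C4 ketone, so the pair maps onto the OCH2 of an ethoxy group on C8a and the diazo carbon of a 2-diazopropanoyl group on C4a.
- Further back, the diazo group, the silyl ethers and the methyl ester are unpicked. Then the aryl–C3′ bond of the hexanoate chain is cut (to (E)-hex-2-enal), then the C6–prenyl bond and the O1–ethyl bond, which leads to flopropione.
- Forward: flopropione is ethylated on one ortho oxygen (MOM on, ethyl on, MOM off) and prenylated between the two free hydroxyls. It is then joined to hexenal at the last free ring carbon, which closes a temporary lactol ring onto the para oxygen; this is oxidised to the lactone and opened with methoxide.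
- Silylation and diazo transfer give the diazo ketone. The pyranone ring closes in the second-to-last step by C–H insertion, and desilylation ends the route.
- Stereochemistry: the side-chain centre (3R) comes from a diarylprolinol silyl ether iminium catalyst. C2 (R) and C3 (S), cis, come from a chiral dirhodium carboxylate in the insertion and see no base afterwards.

Key step: step 10

Remark: the facial sense of the dirhodium catalyst in step 10 cannot be predicted with certainty for this substrate; whichever enantiomer of the tert-leucinate complex delivers 15 in a trial run would be used.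

**Route**

Step 1
Reactants: 1 flopropione, 1-(2,4,6-trihydroxyphenyl)propan-1-one
Product: 2 1-[2-hydroxy-4,6-bis(methoxymethoxy)phenyl]propan-1-one
Conditions: MOMCl (2.2 equiv), i-Pr2NEt, CH2Cl2, 0 °C to rt
Reagents that add atoms: chloromethyl methyl ether, COCCl
Why: Selective O-alkylation (MOM ether formation): the para hydroxyl and one of the two equivalent ortho hydroxyls should react, while the other ortho hydroxyl is held in a hydrogen bond to the ketone and stays free, the usual behaviour of 2,4,6-trihydroxyaryl ketones.

Step 2
Reactants: 2 the bis-MOM phenol; 3 iodoethane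
Product: 4 1-[2-ethoxy-4,6-bis(methoxymethoxy)phenyl]propan-1-one
Conditions: EtI (1.5 equiv), K2CO3, DMF, 50 °C
Reagents that add atoms: iodoethane (compound 3), CCI
Why: Williamson ether synthesis on the one free, chelated phenol under warm carbonate conditions, which places the ethyl group on the oxygen that becomes O1 of the chromanone; MOM acetals and the ketone are stable to K2CO3.

Step 3
Reactants: 4 the ethyl ether
Product: 5 1-(2-ethoxy-4,6-dihydroxyphenyl)propan-1-one
Conditions: 3 M aq HCl, MeOH, 50 °C
Reagents that add atoms: none
Why: Acid-catalysed cleavage of the two MOM acetals (transacetalisation to dimethoxymethane) should free the para and the second ortho phenol without touching the aryl ethyl ether, and it is done before the acid-sensitive prenyl group is present.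

Step 4
Reactants: 5 the ethoxy diphenol; 6 1-bromo-3-methylbut-2-ene
Product: 7 1-[6-ethoxy-2,4-dihydroxy-3-(3-methylbut-2-enyl)phenyl]propan-1-one
Conditions: prenyl bromide (1.05 equiv), 10% aq KOH, 0 °C; then dilute HCl
Reagents that add atoms: 1-bromo-3-methylbut-2-ene (compound 6), CC(C)=CCBr
Why: Nuclear C-prenylation of a phenoxide (C-alkylation of an acylphloroglucinol dianion): the ring carbon flanked by both oxyanions behaves like the central carbon of a 1,3-dicarbonyl enolate and should be alkylated in preference to the CH next to the ethoxy group, which leaves exactly one ring CH for the side chain.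

Step 5
Reactants: 7 the prenylated diphenol; 8 (E)-hex-2-enal
Product: 9 1-[(4R)-5-ethoxy-2,7-dihydroxy-8-(3-methylbut-2-enyl)-4-propyl-3,4-dihydro-2H-chromen-6-yl]propan-1-one (lactol; both C2 epimers)
Conditions: (S)-α,α-diphenylprolinol trimethylsilyl ether (20 mol %), PhCO2H (20 mol %), toluene, 0 °C to rt
Reagents that add atoms: (E)-hex-2-enal (compound 8), CCC/C=C/C=O
Why: Iminium-catalysed asymmetric Friedel–Crafts alkylation with hemiacetalisation, a reaction known for naphthols, sesamol and other electron-rich phenols: the last free ring carbon, activated by three oxygen substituents, should add to the β-carbon of the E-configured iminium ion on the face opposite the diphenyl(silyloxy)methyl group of the (S)-catalyst, which sets the 4R centre, and the adjacent para hydroxyl then traps the aldehyde as the lactol.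

Step 6
Reactants: 9 the lactol
Product: 10 (4R)-5-ethoxy-7-hydroxy-8-(3-methylbut-2-enyl)-6-propanoyl-4-propyl-3,4-dihydro-2H-chromen-2-one
Conditions: (n-Pr4N)RuO4 (5 mol %), N-methylmorpholine N-oxide, 4 Å molecular sieves, CH2Cl2, rt
Reagents that add atoms: none
Why: Ley–Griffith oxidation of the lactol to the lactone with catalytic perruthenate and the amine oxide, mild enough to leave the chelated phenol, the prenyl double bond and the benzylic stereocentre unchanged.

Step 7
Reactants: 10 the lactone
Product: 11 methyl (3R)-3-[2-ethoxy-4,6-dihydroxy-5-(3-methylbut-2-enyl)-3-propanoylphenyl]hexanoate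
Conditions: NaOMe (2.5 equiv), MeOH, 0 °C; AcOH quench; crude product used at once
Reagents that add atoms: methanol (delivered as NaOMe in MeOH), CO
Why: Transesterification of the aryl lactone by methoxide (methanolysis) should give the methyl ester and free the phenol that becomes the C7 hydroxyl; the benzylic centre is not acidic and the ring could only re-close onto the same oxygen, so neither configuration nor regiochemistry is at risk.

Step 8
Reactants: 11 the dihydroxy ester
Product: 12 methyl (3R)-3-[2,4-bis(tert-butyldimethylsilyloxy)-6-ethoxy-3-(3-methylbut-2-enyl)-5-propanoylphenyl]hexanoate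
Conditions: TBSOTf (2.5 equiv), 2,6-lutidine, CH2Cl2, −78 to 0 °C
Reagents that add atoms: tert-butyldimethylsilyl trifluoromethanesulfonate, CC(C)(C)[Si](C)(C)OS(=O)(=O)C(F)(F)F
Why: Silyl ether formation with the silyl triflate and a hindered pyridine base, fast enough at low temperature to cap both flanked phenols before the hydroxy ester can re-lactonise; no later step uses hydroxide, alkoxide or carbonate in a protic medium, which would cleave aryl silyl ethers.

Step 9
Reactants: 12 the bis-silyl ethyl ketone
Product: 14 methyl (3R)-3-[2,4-bis(tert-butyldimethylsilyloxy)-5-(2-diazopropanoyl)-6-ethoxy-3-(3-methylbut-2-enyl)phenyl]hexanoate, via the α-trifluoroacetyl ketone 13 (not isolated)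
Conditions: LiN(SiMe3)2 (1.05 equiv), THF, −78 °C; CF3CO2CH2CF3; dilute HCl wash; then MsN3, Et3N, H2O (1 equiv), MeCN, rt
Reagents that add atoms: methanesulfonyl azide, CS(=O)(=O)N=[N+]=[N-]; 2,2,2-trifluoroethyl trifluoroacetate (its atoms stay only in 13), O=C(OCC(F)(F)F)C(F)(F)F
Why: Detrifluoroacetylative diazo transfer (a Regitz-type deacylative diazo transfer): the lithium enolate of the aryl ethyl ketone, whose α-hydrogens are more acidic than those of the ester, should be C-trifluoroacetylated, and the activated methine of 13 then takes up the diazo group from mesyl azide with loss of the trifluoroacetyl group as the sulfonyl amide.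

Step 10
Reactants: 14 the diazo ketone
Product: 15 methyl (3R)-3-[(2R,3S)-5,7-bis(tert-butyldimethylsilyloxy)-2,3-dimethyl-6-(3-methylbut-2-enyl)-4-oxochroman-8-yl]hexanoate
Conditions: Rh2(PTTL)4 (1 mol %; ligand enantiomer chosen for the 2R,3S chromanone), CH2Cl2, −40 to 0 °C, slow addition of 14
Reagents that add atoms: none
Why: Dirhodium tetrakis(N-phthaloyl-tert-leucinate), a chiral carboxylate of divalent rhodium, expels N2 from 14 to give an electrophilic rhodium carbenoid at the future C3, which inserts into one of the two diastereotopic C–H bonds of the OCH2 group on C8a in a concerted, asynchronous transition state in which hydride moves to the carbenoid carbon as C2–C3 develops and the metal leaves. The closest known reaction is the chiral dirhodium carboxylate-catalysed C–H insertion of 2-alkoxyaryl α-diazo ketones, which gives cis-2,3-disubstituted chroman-4-ones. The pyranone ring closes as a six-membered ring by 1,6-insertion, since the position that would give a five-membered ring is occupied by O1, which has no hydrogen, and the methylene next to that oxygen is the most electron-rich C–H bond within reach. C2 and C3 are created together: their cis relationship should follow from the compact insertion transition state and is kept because the medium is neutral, while the absolute sense (2R,3S) is imposed by the chiral carboxylate ligands, the distant side-chain centre having little influence. The step needs C–H insertion to win over 1,2-hydride shift from the C3 methyl group, oxonium-ylide formation at O1 or at a silyloxy oxygen, and addition to the prenyl double bond; low temperature and the bulky carboxylates hold back the hydride shift, the tert-butyldimethylsilyl ethers are poor ylide donors and have no activated C–H bond, and the prenyl alkene on C6 and the ester chain on C8 could reach the carbenoid only through strained bridged transition states.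

Step 11
Reactants: 15 the bis-silyl chromanone
Product: 16 methyl (3R)-3-[(2R,3S)-5,7-dihydroxy-2,3-dimethyl-6-(3-methylbut-2-enyl)-4-oxochroman-8-yl]hexanoate (CNP0068017.1)
Conditions: HF·pyridine, excess pyridine, THF, 0 °C to rt
Reagents that add atoms: none
Why: Fluoride-induced cleavage of the two aryl silyl ethers in a pyridine-buffered medium that is neither basic enough to enolise the ketone nor acidic enough to cyclise the prenyl group onto a phenol, so the cis C2/C3 centres should survive.

**Compound list**

1 | 1-(2,4,6-trihydroxyphenyl)propan-1-one (flopropione) | CCC(=O)c1c(O)cc(O)cc1O | starting material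
2 | 1-[2-hydroxy-4,6-bis(methoxymethoxy)phenyl]propan-1-one | CCC(=O)c1c(O)cc(OCOC)cc1OCOC | intermediate
3 | iodoethane | CCI | starting material
4 | 1-[2-ethoxy-4,6-bis(methoxymethoxy)phenyl]propan-1-one | CCC(=O)c1c(OCC)cc(OCOC)cc1OCOC | intermediate
5 | 1-(2-ethoxy-4,6-dihydroxyphenyl)propan-1-one | CCC(=O)c1c(OCC)cc(O)cc1O | intermediate
6 | 1-bromo-3-methylbut-2-ene | CC(C)=CCBr | starting material
7 | 1-[6-ethoxy-2,4-dihydroxy-3-(3-methylbut-2-enyl)phenyl]propan-1-one | CCC(=O)c1c(O)c(CC=C(C)C)c(O)cc1OCC | intermediate
8 | (E)-hex-2-enal | CCC/C=C/C=O | starting material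
9 | 1-[(4R)-5-ethoxy-2,7-dihydroxy-8-(3-methylbut-2-enyl)-4-propyl-3,4-dihydro-2H-chromen-6-yl]propan-1-one (lactol, C2 epimers) | CCC[C@@H]1CC(O)Oc2c1c(OCC)c(C(=O)CC)c(O)c2CC=C(C)C | intermediate
10 | (4R)-5-ethoxy-7-hydroxy-8-(3-methylbut-2-enyl)-6-propanoyl-4-propyl-3,4-dihydro-2H-chromen-2-one | CCC[C@@H]1CC(=O)Oc2c1c(OCC)c(C(=O)CC)c(O)c2CC=C(C)C | intermediate
11 | methyl (3R)-3-[2-ethoxy-4,6-dihydroxy-5-(3-methylbut-2-enyl)-3-propanoylphenyl]hexanoate | CCC[C@H](CC(=O)OC)c1c(O)c(CC=C(C)C)c(O)c(C(=O)CC)c1OCC | intermediate
12 | methyl (3R)-3-[2,4-bis(tert-butyldimethylsilyloxy)-6-ethoxy-3-(3-methylbut-2-enyl)-5-propanoylphenyl]hexanoate | CCC[C@H](CC(=O)OC)c1c(O[Si](C)(C)C(C)(C)C)c(CC=C(C)C)c(O[Si](C)(C)C(C)(C)C)c(C(=O)CC)c1OCC | intermediate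
13 | methyl (3R)-3-[2,4-bis(tert-butyldimethylsilyloxy)-6-ethoxy-3-(3-methylbut-2-enyl)-5-(4,4,4-trifluoro-2-methyl-3-oxobutanoyl)phenyl]hexanoate | CCC[C@H](CC(=O)OC)c1c(O[Si](C)(C)C(C)(C)C)c(CC=C(C)C)c(O[Si](C)(C)C(C)(C)C)c(C(=O)C(C)C(=O)C(F)(F)F)c1OCC | intermediate
14 | methyl (3R)-3-[2,4-bis(tert-butyldimethylsilyloxy)-5-(2-diazopropanoyl)-6-ethoxy-3-(3-methylbut-2-enyl)phenyl]hexanoate | CCC[C@H](CC(=O)OC)c1c(O[Si](C)(C)C(C)(C)C)c(CC=C(C)C)c(O[Si](C)(C)C(C)(C)C)c(C(=O)C(C)=[N+]=[N-])c1OCC | intermediate
15 | methyl (3R)-3-[(2R,3S)-5,7-bis(tert-butyldimethylsilyloxy)-2,3-dimethyl-6-(3-methylbut-2-enyl)-4-oxochroman-8-yl]hexanoate | CCC[C@H](CC(=O)OC)c1c(O[Si](C)(C)C(C)(C)C)c(CC=C(C)C)c(O[Si](C)(C)C(C)(C)C)c2c1O[C@H](C)[C@H](C)C2=O | intermediate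
16 | methyl (3R)-3-[(2R,3S)-5,7-dihydroxy-2,3-dimethyl-6-(3-methylbut-2-enyl)-4-oxochroman-8-yl]hexanoate | CCC[C@H](CC(=O)OC)c1c(O)c(CC=C(C)C)c(O)c2c1O[C@H](C)[C@H](C)C2=O | target

**Count and risks**

Total step count: 11. Longest linear sequence: 11 steps (1 to 16).

Steps most likely to fail:

1. Step 5. What may go wrong: the acyl-bearing phenol adds too slowly to the iminium ion; the addition reverts through the enamine, so that facial selectivity is eroded; or 1,2-addition to the iminium carbon leads on to a 2H-chromene. Fallback (sets out from 7, comes back at 10, replaces steps 5 and 6): 7 is heated with butanal and Meldrum's acid in pyridine at about 90 °C. Knoevenagel condensation gives 5-butylidene-2,2-dimethyl-1,3-dioxane-4,6-dione F1 in the flask. The free ring carbon of 7 adds to it in a Michael reaction, and the neighbouring para hydroxyl opens the dioxanedione with loss of acetone and carbon dioxide. This is a known three-component route from phloroglucinols to 4-substituted dihydrocoumarins and should give racemic 5-ethoxy-7-hydroxy-8-(3-methylbut-2-enyl)-6-propanoyl-4-propyl-3,4-dihydro-2H-chromen-2-one F2. Preparative chromatography on a chiral stationary phase then separates 10 from (4S)-5-ethoxy-7-hydroxy-8-(3-methylbut-2-enyl)-6-propanoyl-4-propyl-3,4-dihydro-2H-chromen-2-one F3, which is discarded.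

2. Step 10. What may go wrong: the carbenoid is diverted into 1,2-hydride shift from the C3 methyl group or into ylide formation at an ether oxygen, or the chiral ligand sphere fails to tell apart the two diastereotopic methylene hydrogens in this crowded, fully substituted arene (poor facial selectivity). Fallback (sets out from 14, comes back at 15): absolute control by the catalyst is given up and only the relative configuration is asked of the insertion. 14 is decomposed with the achiral, very bulky dirhodium tetrakis(triphenylacetate), Rh2(O2CCPh3)4, in CH2Cl2 at −78 °C; carboxylates of this size are the known remedy against hydride shift in α-alkyl carbenoids. The cis pair should result, that is 15 together with methyl (3R)-3-[(2S,3R)-5,7-bis(tert-butyldimethylsilyloxy)-2,3-dimethyl-6-(3-methylbut-2-enyl)-4-oxochroman-8-yl]hexanoate F4. Because the side-chain centre is fixed, these two are diastereomers and would be separated by chromatography on silica; F4 is set aside.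

3. Step 4. What may go wrong: loss of site selectivity in the ambident dianion, with alkylation on oxygen, at the ring carbon next to the ethoxy group, or twice. Fallback (sets out from 2, comes back at 7, replaces steps 2 to 4): the chelated phenol of 2 is alkylated with prenyl bromide (K2CO3, acetone, reflux) to 1-[2,4-bis(methoxymethoxy)-6-(3-methylbut-2-enyloxy)phenyl]propan-1-one F5. Heating in N,N-diethylaniline at about 200 °C should bring about the para-Claisen–Cope rearrangement. The prenyl group moves by two consecutive [3,3] shifts to the ring carbon para to the ether oxygen, the one between the two MOM ethers, and the chelated phenol is regenerated in 1-[6-hydroxy-2,4-bis(methoxymethoxy)-3-(3-methylbut-2-enyl)phenyl]propan-1-one F6. Ethylation as in step 2 (EtI, K2CO3, DMF) gives 1-[6-ethoxy-2,4-bis(methoxymethoxy)-3-(3-methylbut-2-enyl)phenyl]propan-1-one F7, and brief treatment with dilute HCl in MeOH at room temperature removes both MOM groups to give 7.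

Further compounds
F1 | step 5 | 5-butylidene-2,2-dimethyl-1,3-dioxane-4,6-dione | CCCC=C1C(=O)OC(C)(C)OC1=O
F2 | step 5 | racemic 5-ethoxy-7-hydroxy-8-(3-methylbut-2-enyl)-6-propanoyl-4-propyl-3,4-dihydro-2H-chromen-2-one | CCCC1CC(=O)Oc2c1c(OCC)c(C(=O)CC)c(O)c2CC=C(C)C
F3 | step 5 | (4S)-5-ethoxy-7-hydroxy-8-(3-methylbut-2-enyl)-6-propanoyl-4-propyl-3,4-dihydro-2H-chromen-2-one | CCC[C@H]1CC(=O)Oc2c1c(OCC)c(C(=O)CC)c(O)c2CC=C(C)C
F4 | step 10 | methyl (3R)-3-[(2S,3R)-5,7-bis(tert-butyldimethylsilyloxy)-2,3-dimethyl-6-(3-methylbut-2-enyl)-4-oxochroman-8-yl]hexanoate | CCC[C@H](CC(=O)OC)c1c(O[Si](C)(C)C(C)(C)C)c(CC=C(C)C)c(O[Si](C)(C)C(C)(C)C)c2c1O[C@@H](C)[C@@H](C)C2=O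
F5 | step 4 | 1-[2,4-bis(methoxymethoxy)-6-(3-methylbut-2-enyloxy)phenyl]propan-1-one | CCC(=O)c1c(OCC=C(C)C)cc(OCOC)cc1OCOC
F6 | step 4 | 1-[6-hydroxy-2,4-bis(methoxymethoxy)-3-(3-methylbut-2-enyl)phenyl]propan-1-one | CCC(=O)c1c(O)cc(OCOC)c(CC=C(C)C)c1OCOC
F7 | step 4 | 1-[6-ethoxy-2,4-bis(methoxymethoxy)-3-(3-methylbut-2-enyl)phenyl]propan-1-one | CCC(=O)c1c(OCC)cc(OCOC)c(CC=C(C)C)c1OCOC
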